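## Structural features

The target is a C2-symmetric dimer of acacetin. Each half is a 5,7-dihydroxy-2-(4-methoxyphenyl)-4H-chromen-4-one: a phloroglucinol-type ring A fused to a γ-pyranone ring C, which carries the anisyl ring B at C2. The halves are joined by one bond only, C8–C8'', between the two rings A. There is no stereogenic centre. The only stereochemical element is the C8–C8'' axis, which has four ortho substituents (C7–O7 and C8a–O1 on one side, C7''–O7'' and C8a''–O1'' on the other); it is written without a descriptor. The fragile points are the 4'- and 4'''-methyl ethers, which must survive while four phenols are set free, the pyranone rings, which are opened by hard nucleophiles, and the electron-rich rings A, which react with electrophiles at C6. The real difficulty is forming a tetra-ortho-oxygenated biaryl bond, and forming it at C8 rather than at C6, which is also ortho to O7 and is electronically similar. The key step uses the fact that O7 and O7'' sit ortho to the axis on either side. A one-carbon link between them turns the C8–C8'' bond formation into closure of the seven-membered ring C8–C7–O7–CH2–O7''–C7''–C8'' (a dibenzo[d,f][1,3]dioxepine).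

## Logic of the disconnections

8 to 7. The four phenolic O–H bonds at O7, O7'', O5 and O5'' of 8 are traded for one methylene formal across O7/O7'' and two O5–CH3 ethers, which gives 7. The formal is the remnant of the tether that makes the biaryl bond, and the 5-O-methyl groups are what steer the iodination. Both kinds of C–O bond are the ones a boron Lewis acid attacks first (an acetal, and ethers peri to the C4 carbonyl), so no separate deprotection steps are added. The forward step must open the formal and cleave two chelated methyl ethers while leaving the 4'- and 4'''-methyl ethers. The one-carbon fragment that is released must not attack the freed rings A.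

7 to 6. The C8–C8'' bond is cut inside the seven-membered ring, giving the open, symmetrical diiodide 6. This is the only carbon–carbon bond between the halves, so the cut removes the ring, the axis and all steric congestion at once. The forward step, a reductive coupling by zerovalent nickel, must be intramolecular and must beat hydrodeiodination and chain formation. The tether does not choose the site: a seven-membered ring would close just as well through C6, since C6 is also ortho to O7. The position of the iodine atoms alone fixes the regiochemistry, so 6 must be regiochemically pure.

6 to 4 and 5. The two C8–I bonds are cut, leaving the halogen-free bis-ether 4 and the electrophilic iodine source 5. The gain is that the halogen is introduced late by aromatic substitution on the assembled dimer. The forward step must iodinate C8 and not C6 or C3' of ring B. For this reason O5 is alkylated before iodination: a free, chelated 5-hydroxyl would direct the electrophile to C6.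

4 to 1 and 2, by way of 3. The two O5–CH3 bonds are cut to give 3, and the two O7–CH2 bonds are cut to give two molecules of 1 and one of 2. Compound 1 already holds rings A, B and C and the 4'-methyl ether, so all later steps are functional-group chemistry plus one C–C bond. The forward step requires that the 7-hydroxyl react before the hydrogen-bonded 5-hydroxyl and that 2 be used at half an equivalent. Both alkylations need the same base and solvent and are therefore run in one flask.

## Other disconnections considered

Alternative 1: The cut goes through both rings A at C6–C7 and C4a–C8a. C7, C8 and C8a of each ring then come from one malonate end of tetramethyl ethane-1,1,2,2-tetracarboxylate A1, whose central bond is the future C8–C8'' bond. C4a, C5 and C6 come from dimethyl 3-methoxyglutaconate A2. In the forward step the dienolate of A2 would acylate through both of its α-carbons onto the two esters at each end of A1. After enolisation this would give the biphenyl tetraester A3.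
- In its favour: the axis exists from the start as an sp3–sp3 bond, so no hindered aryl–aryl coupling is needed and there is no C6/C8 question at the axis. On both points it is better than the chosen plan. The building blocks are cheap and the symmetry is used.
- Against it: the methine hydrogens of A1 are the most acidic in the mixture. Their removal would turn each malonate end into an enolate with poorly electrophilic esters, so a fourfold Claisen condensation by a stabilised dienolate is insecure. The dienolate of A2 can also react at oxygen or only once.
- On structure: A3 still lacks rings C and B. In each ring two equivalent esters must be told apart (one removed to leave C6–H, one built into C4, C3, C2 and the anisyl group).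
- On mechanism: the chosen nickel coupling is the better-precedented event. The final chelation-controlled removal of the 5-O-methyl groups would be the same in both plans, so that point is equal.
- On step economy: well over ten operations would be expected after A3, against four from 1.

Alternative 2: The cut removes ring A'' by disconnecting C8a''–C8'', C6''–C7'' and C4a''–C8a''. The forward step is a Danheiser benzannulation: 3-ethoxycyclobut-2-en-1-one A4 is heated with the aryl siloxyalkyne A5. The sequence is four-electron ring opening to a vinylketene, [2+2] addition to the ynol ether, a second four-electron opening, six-electron closure and tautomerisation. It would give the biphenylol A6 with the aryl group between the free hydroxyl and the silyl ether.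
- In its favour: the pericyclic cascade dictates the substitution pattern of the new ring, so the tetra-ortho-substituted biaryl arises without a metal-mediated coupling. On predictability of that bond it is the equal of the chosen plan, perhaps better. The three oxygens of ring A'' come out differentiated, which would be better than the chosen plan if an unsymmetrical analogue were wanted.
- Against it: the target is symmetrical and this plan makes the two rings A by different chemistry. A5 is a di-ortho-substituted aryl ynol ether that needs its own multistep preparation and is hindered at the reacting carbon.
- On structure: after A6 both rings still need C-acylation at C4a and C4a'', two pyranone closures and removal of five protecting groups of four kinds.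
- On mechanism: the cascade is well understood and is not inferior to the nickel step.
- On step economy: clearly worse. A count in the mid-teens would be expected, against four.

Alternative 3: The cut removes both rings C at C4a–C4, C4–C3 and O1–C2. In the forward step the diiodobiphenol A7, two molecules of 4-ethynylanisole A8 and two of carbon monoxide A10 would react under PdCl2(PPh3)2 and an amine base. Two carbonylative Sonogashira couplings and two 6-endo oxa-Michael closures would give the tetrabenzyl ether A9.
- In its favour: one operation builds both pyranones and attaches both rings B. The metal is catalytic, which is better than the stoichiometric nickel of the chosen plan. A9 would be unmasked by hydrogenolysis over Pd/C, which has no selectivity issue against the 4'-methyl ethers; this is better than the Lewis-acid end game chosen here.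
- Against it: the hindered biaryl problem is only moved into the preparation of A7, which needs an oxidative phenol dimerisation and a twofold iodination between a hydroxyl and a benzyloxy group instead of between two benzyloxy groups. That regiochemical question is equal to the C6/C8 question of the chosen plan. Each o-iodophenol can also close 5-exo to an aurone or couple without carbon monoxide to a benzofuran, and the desired path must be followed twice in one molecule next to a twisted, crowded axis. Carbon monoxide is a toxic gas, so the step is less safe to run.
- On structure: it is the most convergent of the three alternatives.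
- On mechanism: it is less secure than a single tether-enforced reductive elimination.
- On step economy: about six or seven operations from a simple phloroglucinol ether would be expected, close to the four of the chosen plan but not better.

Key step: step 3

Assumption: the target is written without an axial descriptor, so the C8–C8'' axis is left uncontrolled and 8 is made as the racemic mixture of atropisomers.

Step 1
Reactants: 1 acacetin, 5,7-dihydroxy-2-(4-methoxyphenyl)-4H-chromen-4-one (two equivalents); 2 diiodomethane (one equivalent)
Product: 4 bis{[5-methoxy-2-(4-methoxyphenyl)-4-oxo-4H-chromen-7-yl]oxy}methane, via bridged bis(5-hydroxyflavone) 3 (not isolated)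
Conditions: K2CO3, DMF, 65 °C; then MeI, 50 °C (same flask)
Reagents that add atoms: diiodomethane (compound 2), ICI; iodomethane, CI
Why: Double Williamson ether synthesis: K2CO3 ionises only the acidic 7-hydroxyl (the 5-hydroxyl is held in a hydrogen bond to the C4 carbonyl), and the aryl iodomethyl ether formed first is a much better electrophile than 2, so a second phenoxide should capture it to give the symmetrical formal 3. Iodomethane and the same base should then methylate the two chelated 5-hydroxyls, which need the longer, warmer second stage; the formal is stable to base, and any unbridged 1 ends as a monomeric trimethyl ether that is easy to separate from the dimer.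

Step 2
Reactants: 4 bis{[5-methoxy-2-(4-methoxyphenyl)-4-oxo-4H-chromen-7-yl]oxy}methane; 5 N-iodosuccinimide (2.3 equivalents)
Product: 6 bis{[8-iodo-5-methoxy-2-(4-methoxyphenyl)-4-oxo-4H-chromen-7-yl]oxy}methane
Conditions: NIS, CF3CO2H (cat.), MeCN–CH2Cl2, 0 °C to rt, dark
Reagents that add atoms: N-iodosuccinimide (compound 5), O=C1CCC(=O)N1I
Why: Electrophilic aromatic iodination: with O5 alkylated, C8 is ortho to O7 and O1 and para to the freely donating 5-methoxy group, and it is less crowded than C6, which lies between two alkoxy groups; 5,7-dialkoxyflavones are known to take iodine at C8. Ring B is deactivated by conjugation with the pyranone, and the diaryl formal should tolerate catalytic acid.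

Step 3
Reactants: 6 bis{[8-iodo-5-methoxy-2-(4-methoxyphenyl)-4-oxo-4H-chromen-7-yl]oxy}methane
Product: 7 7,7''-O-methylene-bridged 5,5''-di-O-methyl derivative of the target (dibenzo[d,f][1,3]dioxepine whose two benzo rings are the rings A of two 5-methoxy-2-(4-methoxyphenyl)chromen-4-one units joined C8–C8''; racemic)
Conditions: Ni(cod)2 (2.5 equiv), PPh3 (5 equiv), DMF, 55 °C, slow addition of 6 (high dilution), argon
Reagents that add atoms: none
Why: Zerovalent nickel adds oxidatively to one C8–I bond to give an arylnickel iodide of divalent nickel, and the tether holds the second C8''–I bond next to the metal; either a second oxidative addition at another nickel centre followed by aryl transfer between the two divalent nickel centres, or addition of the second C–I bond to a monovalent arylnickel species, should lead to a diarylnickel intermediate in an eight-membered nickelacycle (Ni, C8, C7, O, CH2, O, C7'', C8''). Reductive elimination from this species forms the C8–C8'' bond, contracts the metallacycle to the seven-membered dibenzo[d,f][1,3]dioxepine and releases NiI2. The closest known reaction type is the nickel-mediated reductive homocoupling of aryl halides (Ullmann-type, Yamamoto coupling) in its tethered, intramolecular form, which is established for closing biaryl-containing rings from bis(iodoaryl) ethers. The ring is closed by C(sp2)–C(sp2) reductive elimination between the two carbons ortho to the formal oxygens. No stereocentre is created: the product is a twisted bridged biaryl formed as a racemate, and nothing in substrate or reagent biases the sense of twist. The step needs ring closure to win over hydrodeiodination and over chain-forming intermolecular coupling; the short one-carbon tether, excess Ni(cod)2 and slow addition at high dilution are meant to secure this. Site selectivity rests entirely on the iodine atoms, because the tether could equally close a seven-membered ring through C6; the aryl methyl ethers, the formal and the pyranone carbonyls should be inert to zerovalent nickel under these conditions.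

Step 4
Reactants: 7 7,7''-O-methylene-bridged 5,5''-di-O-methyl derivative of the target
Product: 8 5,5'',7,7''-tetrahydroxy-2,2''-bis(4-methoxyphenyl)-8,8''-bi(4H-chromene)-4,4''-dione (racemic about the C8–C8'' axis)
Conditions: BCl3 (1 M in CH2Cl2, 8 equiv), CH2Cl2, −78 °C to rt; then ice-cold 1 M HCl–THF, rt
Reagents that add atoms: none
Why: Lewis-acid ether cleavage: BCl3 bound to each C4 carbonyl should cleave the peri 5-methoxy group through a six-membered boron chelate and open the formal to an aryloxymethyl chloride, which hydrolyses in the cold, dilute acidic work-up. The unchelated 4'- and 4'''-methoxy groups are cleaved far more slowly by BCl3 and should remain; no stereocentre is involved.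

Compound list

1 | acacetin, 5,7-dihydroxy-2-(4-methoxyphenyl)-4H-chromen-4-one | COc1ccc(-c2cc(=O)c3c(O)cc(O)cc3o2)cc1 | starting material
2 | diiodomethane | ICI | starting material
3 | bis{[5-hydroxy-2-(4-methoxyphenyl)-4-oxo-4H-chromen-7-yl]oxy}methane (formed in the flask in step 1, not isolated) | COc1ccc(-c2cc(=O)c3c(O)cc(OCOc4cc(O)c5c(=O)cc(-c6ccc(OC)cc6)oc5c4)cc3o2)cc1 | intermediate
4 | bis{[5-methoxy-2-(4-methoxyphenyl)-4-oxo-4H-chromen-7-yl]oxy}methane | COc1ccc(-c2cc(=O)c3c(OC)cc(OCOc4cc(OC)c5c(=O)cc(-c6ccc(OC)cc6)oc5c4)cc3o2)cc1 | intermediate
5 | N-iodosuccinimide | O=C1CCC(=O)N1I | starting material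
6 | bis{[8-iodo-5-methoxy-2-(4-methoxyphenyl)-4-oxo-4H-chromen-7-yl]oxy}methane | COc1ccc(-c2cc(=O)c3c(OC)cc(OCOc4cc(OC)c5c(=O)cc(-c6ccc(OC)cc6)oc5c4I)c(I)c3o2)cc1 | intermediate
7 | 7,7''-O-methylene-bridged 5,5''-di-O-methyl derivative of the target (racemic) | COc1ccc(-c2cc(=O)c3c(OC)cc4OCOc5cc(OC)c6c(=O)cc(-c7ccc(OC)cc7)oc6c5-c4c3o2)cc1 | intermediate
8 | 5,5'',7,7''-tetrahydroxy-2,2''-bis(4-methoxyphenyl)-8,8''-bi(4H-chromene)-4,4''-dione (racemic about the axis) | COc1ccc(-c2cc(=O)c3c(O)cc(O)c(-c4c(O)cc(O)c5c(=O)cc(-c6ccc(OC)cc6)oc45)c3o2)cc1 | target

Total step count: 4. Longest linear sequence: 4 steps, from 1 to 8.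

Steps least certain to work

Key step (step 3). The most likely failures are hydrodeiodination of the arylnickel intermediates and intermolecular chain growth. Both compete because reductive elimination from a diarylnickel with four ortho oxygens is slow, and the pyranone enones may also bind the zerovalent metal. The fallback changes the bond-forming mechanism to a transmetalation. Setting out from 6, one C–I bond would be converted in the flask by Miyaura borylation (PdCl2(dppf), B2pin2, KOAc, dioxane, 90 °C, high dilution) into the mono-boronate {[8-iodo-5-methoxy-2-(4-methoxyphenyl)-4-oxo-4H-chromen-7-yl]oxy}{[5-methoxy-2-(4-methoxyphenyl)-4-oxo-8-(4,4,5,5-tetramethyl-1,3,2-dioxaborolan-2-yl)-4H-chromen-7-yl]oxy}methane F1. Addition of aqueous K2CO3 would then start the intramolecular Suzuki–Miyaura coupling of F1, which rejoins the route at 7.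

Step 2. The most likely failure is leakage of the iodination to C6 (or to C3' of ring B), or a stop at the mono-iodide through poor solubility. On a dimer any such leakage is doubled, regioisomeric dimers would be hard to separate, and the tether cannot correct a misplaced iodine. The fallback moves the iodination to the monomer stage, where the regioisomer can be removed and the position checked before dimerisation.
- Setting out from 1, benzyl bromide and K2CO3 in DMF would give 7-O-benzylacacetin F2.
- Iodomethane in the same flask would methylate F2 to 7-(benzyloxy)-5-methoxy-2-(4-methoxyphenyl)-4H-chromen-4-one F3.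
- NIS with catalytic CF3CO2H would give 7-(benzyloxy)-8-iodo-5-methoxy-2-(4-methoxyphenyl)-4H-chromen-4-one F4, to be purified by crystallisation.
- Trifluoroacetic acid with pentamethylbenzene as cation scavenger would remove the benzyl group without touching the C–I bond or the methyl ethers, giving 7-hydroxy-8-iodo-5-methoxy-2-(4-methoxyphenyl)-4H-chromen-4-one F5.
- Two molecules of F5 with one of 2 and K2CO3 in DMF would rejoin the route at 6.

Step 4. The most likely failures are re-attack of the liberated one-carbon electrophile (the aryloxymethyl chloride or formaldehyde) on C6 of the freed phloroglucinol-type rings, slow opening of the seven-membered formal, and gradual loss of the 4'-methyl ethers if long exposure is needed. The fallback separates the two deprotections and removes the methylene carbon in a non-electrophilic form. Setting out from 7, BF3·OEt2 and ethane-1,2-dithiol in CH2Cl2 would transfer the CH2 group to sulfur as 1,3-dithiolane and give 7,7''-dihydroxy-5,5''-dimethoxy-2,2''-bis(4-methoxyphenyl)-8,8''-bi(4H-chromene)-4,4''-dione F6. BCl3 in CH2Cl2 at 0 °C would then cleave only the two chelated 5-O-methyl ethers and rejoin the route at 8.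

Further compounds

F1 | step 3 | {[8-iodo-5-methoxy-2-(4-methoxyphenyl)-4-oxo-4H-chromen-7-yl]oxy}{[5-methoxy-2-(4-methoxyphenyl)-4-oxo-8-(4,4,5,5-tetramethyl-1,3,2-dioxaborolan-2-yl)-4H-chromen-7-yl]oxy}methane | COc1ccc(-c2cc(=O)c3c(OC)cc(OCOc4cc(OC)c5c(=O)cc(-c6ccc(OC)cc6)oc5c4I)c(B7OC(C)(C)C(C)(C)O7)c3o2)cc1
F2 | step 2 | 7-(benzyloxy)-5-hydroxy-2-(4-methoxyphenyl)-4H-chromen-4-one (7-O-benzylacacetin) | COc1ccc(-c2cc(=O)c3c(O)cc(OCc4ccccc4)cc3o2)cc1
F3 | step 2 | 7-(benzyloxy)-5-methoxy-2-(4-methoxyphenyl)-4H-chromen-4-one | COc1ccc(-c2cc(=O)c3c(OC)cc(OCc4ccccc4)cc3o2)cc1
F4 | step 2 | 7-(benzyloxy)-8-iodo-5-methoxy-2-(4-methoxyphenyl)-4H-chromen-4-one | COc1ccc(-c2cc(=O)c3c(OC)cc(OCc4ccccc4)c(I)c3o2)cc1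
F5 | step 2 | 7-hydroxy-8-iodo-5-methoxy-2-(4-methoxyphenyl)-4H-chromen-4-one | COc1ccc(-c2cc(=O)c3c(OC)cc(O)c(I)c3o2)cc1
F6 | step 4 | 7,7''-dihydroxy-5,5''-dimethoxy-2,2''-bis(4-methoxyphenyl)-8,8''-bi(4H-chromene)-4,4''-dione | COc1ccc(-c2cc(=O)c3c(OC)cc(O)c(-c4c(O)cc(OC)c5c(=O)cc(-c6ccc(OC)cc6)oc45)c3o2)cc1
A1 | alternative 1 | tetramethyl ethane-1,1,2,2-tetracarboxylate | COC(=O)C(C(=O)OC)C(C(=O)OC)C(=O)OC
A2 | alternative 1 | dimethyl (E)-3-methoxypent-2-enedioate (dimethyl 3-methoxyglutaconate) | COC(=O)/C=C(/OC)CC(=O)OC
A3 | alternative 1 | tetramethyl 2,2',6,6'-tetrahydroxy-4,4'-dimethoxybiphenyl-3,3',5,5'-tetracarboxylate | COC(=O)c1c(O)c(-c2c(O)c(C(=O)OC)c(OC)c(C(=O)OC)c2O)c(O)c(C(=O)OC)c1OC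
A4 | alternative 2 | 3-ethoxycyclobut-2-en-1-one | CCOC1=CC(=O)C1
A5 | alternative 2 | ({[2,6-bis(benzyloxy)-4-methoxyphenyl]ethynyl}oxy)tri(propan-2-yl)silane | COc1cc(OCc2ccccc2)c(C#CO[Si](C(C)C)(C(C)C)C(C)C)c(OCc2ccccc2)c1
A6 | alternative 2 | 2',6'-bis(benzyloxy)-4-ethoxy-4'-methoxy-6-(triisopropylsilyloxy)biphenyl-2-ol | CCOc1cc(O)c(-c2c(OCc3ccccc3)cc(OC)cc2OCc2ccccc2)c(O[Si](C(C)C)(C(C)C)C(C)C)c1
A7 | alternative 3 | 4,4',6,6'-tetrakis(benzyloxy)-3,3'-diiodobiphenyl-2,2'-diol | Oc1c(I)c(OCc2ccccc2)cc(OCc2ccccc2)c1-c1c(O)c(I)c(OCc2ccccc2)cc1OCc1ccccc1
A8 | alternative 3 | 4-ethynylanisole (1-ethynyl-4-methoxybenzene) | COc1ccc(C#C)cc1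
A9 | alternative 3 | 5,5'',7,7''-tetra-O-benzyl derivative of the target | COc1ccc(-c2cc(=O)c3c(OCc4ccccc4)cc(OCc4ccccc4)c(-c4c(OCc5ccccc5)cc(OCc5ccccc5)c5c(=O)cc(-c6ccc(OC)cc6)oc45)c3o2)cc1
A10 | alternative 3 | carbon monoxide | [C-]#[O+]
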